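**Assumption:** the target has no stereocentre and its diaryl ether bonds rotate freely, so it is achiral and needs no stereocontrol; 2,4,6-trimethoxyphenol and 2,3,4-trimethoxyphenol are taken as purchasable.

Ring letters: A = end ring whose ether oxygen sits between two OH (2,4,6-trihydroxyphenyl); B, C, E, F = 2,6-dioxygenated 1,4-phenylene rings; D = pentaoxygenated ring carrying two ortho ether oxygens; G = 3,4,5-trihydroxyphenyl end ring.

## Retrosynthetic overview

1. Target ⇐ global O-demethylation of a hexadeca-O-methyl heptamer phenol that already holds all 23 oxygens.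
2. Each of the six diaryl ether C–O bonds is cut between a hindered phenol oxygen (nucleophile) and the unhindered carbon of the next ring, supplied as an aryl(2,4,6-trimethoxyphenyl)iodonium salt carrying a tosyl-masked phenol.
3. One such reagent (from syringol) supplies rings B, C, E, F and G; a second (from 2,3,4-trimethoxyphenol) supplies ring D with its ortho O/O relationship.
4. No ring is built; the bought rings are joined in the order A → B → C → D → E → F → G, each extension unmasking the next phenol in the same pot.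

## Route

Step 1
Reactants: 1 2,6-dimethoxyphenol (syringol)
Product: 2 4-iodo-2,6-dimethoxyphenol
Conditions: I2 (1.0 equiv), NaHCO3, THF/H2O, 0 °C to rt
Reagents that add atoms: iodine, II
Why: Electrophilic aromatic iodination of the phenoxide, where both ortho positions carry OMe so iodine can enter only para to the phenol oxygen.

Step 2
Reactants: 2 4-iodo-2,6-dimethoxyphenol
Product: 3 4-iodo-2,6-dimethoxyphenyl 4-methylbenzenesulfonate
Conditions: TsCl, Et3N, DMAP (cat.), CH2Cl2, 0 °C to rt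
Reagents that add atoms: tosyl chloride, Cc1ccc(S(=O)(=O)Cl)cc1
Why: DMAP-catalysed O-sulfonylation gives an aryl tosylate that survives the oxidant and acid of step 3 and later serves as an electron-poor, hydroxide-cleavable phenol mask.

Step 3
Reactants: 3 4-iodo-2,6-dimethoxyphenyl 4-methylbenzenesulfonate; 4 1,3,5-trimethoxybenzene
Product: 6 [3,5-dimethoxy-4-(tosyloxy)phenyl](2,4,6-trimethoxyphenyl)iodonium tosylate, via hydroxy(tosyloxy)iodoarene 5 (not isolated)
Conditions: mCPBA (1.0 equiv), TsOH·H2O (1.0 equiv), MeCN, 55 °C; then 4, rt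
Reagents that add atoms: p-toluenesulfonic acid, Cc1ccc(S(=O)(=O)O)cc1 (tosylate counter-ion); mCPBA, OOC(=O)c1cccc(Cl)c1 (its oxygen sits in 5 only and leaves as water)
Why: One-pot Koser-type oxidation of the aryl iodide to the λ3-iodane followed by electrophilic aromatic substitution of the far more nucleophilic 1,3,5-trimethoxybenzene at iodine(III), the standard synthesis of aryl(TMP)iodonium tosylates.

Step 4
Reactants: 7 2,3,4-trimethoxyphenol
Product: 8 6-iodo-2,3,4-trimethoxyphenol
Conditions: I2 (1.0 equiv), NaHCO3, THF/H2O, 0 °C to rt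
Reagents that add atoms: iodine, II
Why: Electrophilic aromatic iodination of the phenoxide, where the para position and one ortho position carry OMe so iodine enters the single free ortho position C6.

Step 5
Reactants: 8 6-iodo-2,3,4-trimethoxyphenol
Product: 9 6-iodo-2,3,4-trimethoxyphenyl 4-methylbenzenesulfonate
Conditions: TsCl, Et3N, DMAP (cat.), CH2Cl2, 0 °C to rt
Reagents that add atoms: tosyl chloride, Cc1ccc(S(=O)(=O)Cl)cc1
Why: DMAP-catalysed O-sulfonylation masks the phenol that will become the ring D ether oxygen in a form stable to step 6.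

Step 6
Reactants: 9 6-iodo-2,3,4-trimethoxyphenyl 4-methylbenzenesulfonate; 4 1,3,5-trimethoxybenzene
Product: 11 [3,4,5-trimethoxy-2-(tosyloxy)phenyl](2,4,6-trimethoxyphenyl)iodonium tosylate, via hydroxy(tosyloxy)iodoarene 10 (not isolated)
Conditions: mCPBA (1.0 equiv), TsOH·H2O (1.0 equiv), MeCN, 55 °C; then 4, rt
Reagents that add atoms: p-toluenesulfonic acid, Cc1ccc(S(=O)(=O)O)cc1 (tosylate counter-ion); mCPBA, OOC(=O)c1cccc(Cl)c1 (its oxygen sits in 10 only and leaves as water)
Why: Same one-pot Koser oxidation and electrophilic aromatic substitution of 1,3,5-trimethoxybenzene at iodine(III) as in step 3.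

Step 7
Reactants: 12 2,4,6-trimethoxyphenol; 6 [3,5-dimethoxy-4-(tosyloxy)phenyl](2,4,6-trimethoxyphenyl)iodonium tosylate
Product: 14 2,6-dimethoxy-4-(2,4,6-trimethoxyphenoxy)phenol (A–B dimer phenol), via tosyl-masked dimer 13 (not isolated)
Conditions: t-BuOK (1.05 equiv), THF, 0 °C, Ar; 6 (1.2 equiv), 0 °C to rt; then aq. KOH, t-BuOH, 80 °C
Reagents that add atoms: none
Why: Proposed new method: a bifunctional aryl(TMP)iodonium reagent delivers a tosyl-masked 4-hydroxy-3,5-dimethoxyphenyl unit — the phenoxide displaces tosylate at iodine(III) and ipso ligand coupling from the T-shaped aryloxy-λ3-iodane transfers the electron-poorer sulfonyloxy aryl while the electron-rich TMP group stays on iodine, C-arylation being excluded because both ortho and the para positions of the phenoxide are substituted, and hydroxide then cleaves the tosylate S–O bond in the same pot to expose the next hindered phenol; closest known reaction type is the metal-free O-arylation of phenols by aryl(2,4,6-trimethoxyphenyl)iodonium tosylates (ligand exchange/ligand coupling), which has not been shown with a reagent carrying a masked phenol or for iterative aryl ether growth.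

Step 8
Reactants: 14 A–B dimer phenol; 6 [3,5-dimethoxy-4-(tosyloxy)phenyl](2,4,6-trimethoxyphenyl)iodonium tosylate
Product: 16 2,6-dimethoxy-4-[2,6-dimethoxy-4-(2,4,6-trimethoxyphenoxy)phenoxy]phenol (A–B–C trimer phenol), via tosyl-masked trimer 15 (not isolated)
Conditions: t-BuOK (1.05 equiv), THF, 0 °C, Ar; 6 (1.2 equiv), 0 °C to rt; then aq. KOH, t-BuOH, 80 °C
Reagents that add atoms: none
Why: Proposed new method: the step 7 one-pot arylation/unmasking repeated — ligand exchange of the hindered, C-blocked phenoxide at iodine(III), ipso ligand coupling of the sulfonyloxy aryl with TMP as the non-transferred ligand, then hydroxide cleavage of the tosylate; closest known reaction type is phenol O-arylation with aryl(TMP)iodonium tosylates.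

Step 9
Reactants: 16 A–B–C trimer phenol; 11 [3,4,5-trimethoxy-2-(tosyloxy)phenyl](2,4,6-trimethoxyphenyl)iodonium tosylate
Product: 18 2,3,4-trimethoxy-6-{2,6-dimethoxy-4-[2,6-dimethoxy-4-(2,4,6-trimethoxyphenoxy)phenoxy]phenoxy}phenol (A–B–C–D tetramer phenol), via tosyl-masked tetramer 17 (not isolated)
Conditions: t-BuOK (1.05 equiv), THF, 0 °C, Ar; 11 (1.3 equiv), 0 to 40 °C; then aq. KOH, t-BuOH, 80 °C
Reagents that add atoms: none
Why: Proposed new method: the same iodonium ligand exchange/ligand coupling with the ortho-masked reagent, whose ortho sulfonyloxy group (ortho effect) together with the electron-rich TMP ligand directs transfer of the ring D aryl to oxygen, after which hydroxide frees the phenol next to the new ether so that the 1,2-dioxygen pattern of ring D is fixed by the reagent; closest known reaction type is the metal-free synthesis of ortho-substituted, hindered diaryl ethers from phenoxides and diaryliodonium salts.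

Step 10
Reactants: 18 A–B–C–D tetramer phenol; 6 [3,5-dimethoxy-4-(tosyloxy)phenyl](2,4,6-trimethoxyphenyl)iodonium tosylate
Product: 20 A–B–C–D–E pentamer phenol (free OH on ring E between its two OMe groups), via tosyl-masked pentamer 19 (not isolated)
Conditions: t-BuOK (1.05 equiv), THF, 0 °C, Ar; 6 (1.3 equiv), 0 to 40 °C; then aq. KOH, t-BuOH, 80 °C
Reagents that add atoms: none
Why: Proposed new method: the step 7 arylation/unmasking on the ring D phenoxide, which is flanked by OMe and OAr and para-blocked by OMe so that only O-arylation by ligand coupling at iodine(III) is open; closest known reaction type is phenol O-arylation with aryl(TMP)iodonium tosylates.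

Step 11
Reactants: 20 A–B–C–D–E pentamer phenol; 6 [3,5-dimethoxy-4-(tosyloxy)phenyl](2,4,6-trimethoxyphenyl)iodonium tosylate
Product: 22 A–B–C–D–E–F hexamer phenol (free OH on ring F between its two OMe groups), via tosyl-masked hexamer 21 (not isolated)
Conditions: t-BuOK (1.05 equiv), THF, 0 °C, Ar; 6 (1.3 equiv), 0 °C to rt; then aq. KOH, t-BuOH, 80 °C
Reagents that add atoms: none
Why: Proposed new method: the step 7 arylation/unmasking repeated (phenoxide ligand exchange at iodine(III), ipso ligand coupling of the sulfonyloxy aryl, hydroxide detosylation); closest known reaction type is phenol O-arylation with aryl(TMP)iodonium tosylates.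

Step 12
Reactants: 22 A–B–C–D–E–F hexamer phenol; 6 [3,5-dimethoxy-4-(tosyloxy)phenyl](2,4,6-trimethoxyphenyl)iodonium tosylate
Product: 24 hexadeca-O-methyl heptamer phenol A–G (free OH at C4 of ring G), via tosyl-masked heptamer 23 (not isolated)
Conditions: t-BuOK (1.05 equiv), THF, 0 °C, Ar; 6 (1.3 equiv), 0 °C to rt; then aq. KOH, t-BuOH, 80 °C
Reagents that add atoms: none
Why: Proposed new method: the step 7 arylation/unmasking a last time, the unmasked ring G oxygen being one of the target hydroxyls; closest known reaction type is phenol O-arylation with aryl(TMP)iodonium tosylates.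

Step 13
Reactants: 24 hexadeca-O-methyl heptamer phenol A–G
Product: 25 target heptamer CNP0304148.0 (seventeen free OH, six diaryl ether bonds)
Conditions: BBr3 (35–40 equiv), CH2Cl2, −78 °C to rt, Ar; then ice-water; reversed-phase or Sephadex LH-20 purification under Ar
Reagents that add atoms: none
Why: Lewis-acid aryl methyl ether cleavage, in which BBr3 coordinates each methoxy oxygen and bromide removes the methyl group by SN2 while the diaryl ether C(sp2)–O bonds are inert, so hydrolysis releases all sixteen remaining phenols.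

## Compound list

1 | 2,6-dimethoxyphenol (syringol) | COc1cccc(OC)c1O | starting material
2 | 4-iodo-2,6-dimethoxyphenol | COc1cc(I)cc(OC)c1O | intermediate
3 | 4-iodo-2,6-dimethoxyphenyl 4-methylbenzenesulfonate | COc1cc(I)cc(OC)c1OS(=O)(=O)c1ccc(C)cc1 | intermediate
4 | 1,3,5-trimethoxybenzene | COc1cc(OC)cc(OC)c1 | starting material
5 | 4-[hydroxy(tosyloxy)-λ3-iodanyl]-2,6-dimethoxyphenyl 4-methylbenzenesulfonate | COc1cc(I(O)OS(=O)(=O)c2ccc(C)cc2)cc(OC)c1OS(=O)(=O)c1ccc(C)cc1 | intermediate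
6 | [3,5-dimethoxy-4-(tosyloxy)phenyl](2,4,6-trimethoxyphenyl)iodonium tosylate | COc1cc(OC)c([I+]c2cc(OC)c(OS(=O)(=O)c3ccc(C)cc3)c(OC)c2)c(OC)c1.Cc1ccc(S(=O)(=O)[O-])cc1 | intermediate
7 | 2,3,4-trimethoxyphenol | COc1ccc(O)c(OC)c1OC | starting material
8 | 6-iodo-2,3,4-trimethoxyphenol | COc1cc(I)c(O)c(OC)c1OC | intermediate
9 | 6-iodo-2,3,4-trimethoxyphenyl 4-methylbenzenesulfonate | COc1cc(I)c(OS(=O)(=O)c2ccc(C)cc2)c(OC)c1OC | intermediate
10 | 6-[hydroxy(tosyloxy)-λ3-iodanyl]-2,3,4-trimethoxyphenyl 4-methylbenzenesulfonate | COc1cc(I(O)OS(=O)(=O)c2ccc(C)cc2)c(OS(=O)(=O)c2ccc(C)cc2)c(OC)c1OC | intermediate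
11 | [3,4,5-trimethoxy-2-(tosyloxy)phenyl](2,4,6-trimethoxyphenyl)iodonium tosylate | COc1cc(OC)c([I+]c2cc(OC)c(OC)c(OC)c2OS(=O)(=O)c2ccc(C)cc2)c(OC)c1.Cc1ccc(S(=O)(=O)[O-])cc1 | intermediate
12 | 2,4,6-trimethoxyphenol | COc1cc(OC)c(O)c(OC)c1 | starting material
13 | 2,6-dimethoxy-4-(2,4,6-trimethoxyphenoxy)phenyl 4-methylbenzenesulfonate (tosyl-masked A–B dimer) | COc1cc(OC)c(Oc2cc(OC)c(OS(=O)(=O)c3ccc(C)cc3)c(OC)c2)c(OC)c1 | intermediate
14 | 2,6-dimethoxy-4-(2,4,6-trimethoxyphenoxy)phenol (A–B dimer phenol) | COc1cc(OC)c(Oc2cc(OC)c(O)c(OC)c2)c(OC)c1 | intermediate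
15 | O-tosylate of 16 (tosyl-masked A–B–C trimer) | COc1cc(OC)c(Oc2cc(OC)c(Oc3cc(OC)c(OS(=O)(=O)c4ccc(C)cc4)c(OC)c3)c(OC)c2)c(OC)c1 | intermediate
16 | 2,6-dimethoxy-4-[2,6-dimethoxy-4-(2,4,6-trimethoxyphenoxy)phenoxy]phenol (A–B–C trimer phenol) | COc1cc(OC)c(Oc2cc(OC)c(Oc3cc(OC)c(O)c(OC)c3)c(OC)c2)c(OC)c1 | intermediate
17 | O-tosylate of 18 (tosyl-masked A–B–C–D tetramer) | COc1cc(OC)c(Oc2cc(OC)c(Oc3cc(OC)c(Oc4cc(OC)c(OC)c(OC)c4OS(=O)(=O)c4ccc(C)cc4)c(OC)c3)c(OC)c2)c(OC)c1 | intermediate
18 | 2,3,4-trimethoxy-6-{2,6-dimethoxy-4-[2,6-dimethoxy-4-(2,4,6-trimethoxyphenoxy)phenoxy]phenoxy}phenol (A–B–C–D tetramer phenol) | COc1cc(OC)c(Oc2cc(OC)c(Oc3cc(OC)c(Oc4cc(OC)c(OC)c(OC)c4O)c(OC)c3)c(OC)c2)c(OC)c1 | intermediate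
19 | O-tosylate of 20 (tosyl-masked pentamer) | COc1cc(OC)c(Oc2cc(OC)c(Oc3cc(OC)c(Oc4cc(OC)c(OC)c(OC)c4Oc4cc(OC)c(OS(=O)(=O)c5ccc(C)cc5)c(OC)c4)c(OC)c3)c(OC)c2)c(OC)c1 | intermediate
20 | 2,6-dimethoxy-4-(2,3,4-trimethoxy-6-{2,6-dimethoxy-4-[2,6-dimethoxy-4-(2,4,6-trimethoxyphenoxy)phenoxy]phenoxy}phenoxy)phenol (A–E pentamer phenol) | COc1cc(OC)c(Oc2cc(OC)c(Oc3cc(OC)c(Oc4cc(OC)c(OC)c(OC)c4Oc4cc(OC)c(O)c(OC)c4)c(OC)c3)c(OC)c2)c(OC)c1 | intermediate
21 | O-tosylate of 22 (tosyl-masked hexamer) | COc1cc(OC)c(Oc2cc(OC)c(Oc3cc(OC)c(Oc4cc(OC)c(OC)c(OC)c4Oc4cc(OC)c(Oc5cc(OC)c(OS(=O)(=O)c6ccc(C)cc6)c(OC)c5)c(OC)c4)c(OC)c3)c(OC)c2)c(OC)c1 | intermediate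
22 | A–F hexamer phenol: 20 extended at its ring E oxygen by a 4-hydroxy-3,5-dimethoxyphenyl unit | COc1cc(OC)c(Oc2cc(OC)c(Oc3cc(OC)c(Oc4cc(OC)c(OC)c(OC)c4Oc4cc(OC)c(Oc5cc(OC)c(O)c(OC)c5)c(OC)c4)c(OC)c3)c(OC)c2)c(OC)c1 | intermediate
23 | O-tosylate of 24 (tosyl-masked heptamer) | COc1cc(OC)c(Oc2cc(OC)c(Oc3cc(OC)c(Oc4cc(OC)c(OC)c(OC)c4Oc4cc(OC)c(Oc5cc(OC)c(Oc6cc(OC)c(OS(=O)(=O)c7ccc(C)cc7)c(OC)c6)c(OC)c5)c(OC)c4)c(OC)c3)c(OC)c2)c(OC)c1 | intermediate
24 | hexadeca-O-methyl heptamer phenol: 22 extended at its ring F oxygen by a 4-hydroxy-3,5-dimethoxyphenyl unit | COc1cc(OC)c(Oc2cc(OC)c(Oc3cc(OC)c(Oc4cc(OC)c(OC)c(OC)c4Oc4cc(OC)c(Oc5cc(OC)c(Oc6cc(OC)c(O)c(OC)c6)c(OC)c5)c(OC)c4)c(OC)c3)c(OC)c2)c(OC)c1 | intermediate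
25 | CNP0304148.0 (achiral heptameric phlorotannin, C42H30O23) | Oc1cc(O)c(Oc2cc(O)c(Oc3cc(O)c(Oc4cc(O)c(O)c(O)c4Oc4cc(O)c(Oc5cc(O)c(Oc6cc(O)c(O)c(O)c6)c(O)c5)c(O)c4)c(O)c3)c(O)c2)c(O)c1 | target

## Step count and risks

Total steps: 13. Longest linear sequence: 10 (steps 1–3, then 7–13). The branch through steps 4–6 joins at step 9.

**Step 7 (proposed new method, repeated in steps 8 and 10–12).** Risks are sulfonyl transfer from the iodonium-activated tosylate of 6 to the phenoxide, single-electron oxidation of the very electron-rich phenoxide by the iodonium salt, and partial TMP transfer. The fallback uses known chemistry, sets out from 12 (with 2 as the aryl source) and comes back at 14. Phenol 2 is O-benzylated (BnBr, K2CO3, DMF) to 2-(benzyloxy)-5-iodo-1,3-dimethoxybenzene F1. This is joined to 12 by a copper-catalysed Ullmann ether synthesis (CuI, picolinic acid, K3PO4, DMSO, 90 °C) to give 2-(benzyloxy)-1,3-dimethoxy-5-(2,4,6-trimethoxyphenoxy)benzene F2. Hydrogenolysis (H2, Pd/C, EtOAc/MeOH) then gives 14.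

**Step 9.** This forms a diaryl ether with three ortho substituents from an ortho-sulfonyloxy reagent on a larger substrate, so it is the most hindered coupling. The fallback sets out from 16 and comes back at 18. Commercial 5-bromo-1,2,3-trimethoxybenzene is lithiated at the only ring C–H type (LDA, THF, −78 °C) and quenched with DMF to give 6-bromo-2,3,4-trimethoxybenzaldehyde F3. Its formyl-activated C–Br bond is coupled with 16 (CuI, picolinic acid, K3PO4, DMSO, 100 °C) to give the tetramer aldehyde 2,3,4-trimethoxy-6-(A–B–C-aryloxy)benzaldehyde F4. Baeyer–Villiger oxidation (mCPBA, NaHCO3, CH2Cl2, 0 °C) gives the tetramer aryl formate F5, and methanolysis (K2CO3, MeOH) gives 18.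

**Step 13.** Sixteen methyl ethers must all be cleaved, and the free polyphenol is very polar and air-sensitive, so incomplete cleavage and loss on purification are both likely. The fallback sets out from 24 and comes back at 25. The crude BBr3 product is not purified but acetylated at once (Ac2O, pyridine, DMAP) to the heptadecaacetate F6, which is stable and can be purified on silica, with under-demethylated material separated and resubmitted. Mild deacetylation under argon (cat. NaOMe, MeOH, then acidic resin) releases 25.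

## Further compounds

F1 | step 7 | 2-(benzyloxy)-5-iodo-1,3-dimethoxybenzene | COc1cc(I)cc(OC)c1OCc1ccccc1
F2 | step 7 | 2-(benzyloxy)-1,3-dimethoxy-5-(2,4,6-trimethoxyphenoxy)benzene | COc1cc(OC)c(Oc2cc(OC)c(OCc3ccccc3)c(OC)c2)c(OC)c1
F3 | step 9 | 6-bromo-2,3,4-trimethoxybenzaldehyde | COc1cc(Br)c(C=O)c(OC)c1OC
F4 | step 9 | 2,3,4-trimethoxy-6-{2,6-dimethoxy-4-[2,6-dimethoxy-4-(2,4,6-trimethoxyphenoxy)phenoxy]phenoxy}benzaldehyde | COc1cc(OC)c(Oc2cc(OC)c(Oc3cc(OC)c(Oc4cc(OC)c(OC)c(OC)c4C=O)c(OC)c3)c(OC)c2)c(OC)c1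
F5 | step 9 | 2,3,4-trimethoxy-6-{2,6-dimethoxy-4-[2,6-dimethoxy-4-(2,4,6-trimethoxyphenoxy)phenoxy]phenoxy}phenyl formate | COc1cc(OC)c(Oc2cc(OC)c(Oc3cc(OC)c(Oc4cc(OC)c(OC)c(OC)c4OC=O)c(OC)c3)c(OC)c2)c(OC)c1
F6 | step 13 | heptadeca-O-acetate of 25 | CC(=O)Oc1cc(OC(C)=O)c(Oc2cc(OC(C)=O)c(Oc3cc(OC(C)=O)c(Oc4cc(OC(C)=O)c(OC(C)=O)c(OC(C)=O)c4Oc4cc(OC(C)=O)c(Oc5cc(OC(C)=O)c(Oc6cc(OC(C)=O)c(OC(C)=O)c(OC(C)=O)c6)c(OC(C)=O)c5)c(OC(C)=O)c4)c(OC(C)=O)c3)c(OC(C)=O)c2)c(OC(C)=O)c1
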